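Locants used throughout: C1 is the quaternary ring carbon (CH2OH, polyene chain), C2 bears the three-carbon arm (a, b, c), C3 is the ring end of the exocyclic alkene to C7, C6 is the methyl carbinol. The synthesis rests on cutting C2–C3, which leads back to an acyclic 1,7-enyne: vinyl on C1, C3≡C7 methyl alkyne, free C1–CH2OH, silylated C6–OH. Divalent titanium held on the C1 CH2O oxygen closes the cyclohexane, sets C2 and the Z C3=C7 geometry at once; iodine then leaves CH2I at carbon a and iodide at C7. The step exploits the cis relation of C1–CH2O and carbon a and of C2 and the C7 carbonyl carbon.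

Key step: step 14

Remarks on the chemistry.
(a) Enyne 20 and diiodide 24 were compared with the target atom by atom: C1 (R), C2 (R in 24, S in the target), C6 (R) and the Z C3=C7 alkene agree in all three, so both are used as drawn.
(b) Design choice for the way to 20: C6 is taken from the chiral pool as (R)-mevalonolactone, whose ring maps onto C2 (carbonyl), C1, C6, C5, C4. C1 is then set relative to C6 by a silicon tether from the C6 oxygen, so no step before the key step has to tell vinyl from the chain or methyl from the alkynyl arm.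
(c) Assumptions: (R)-mevalonolactone and 1-propynyllithium are bought. hF = homofarnesyl = (3E,7E)-4,8,12-trimethyltrideca-3,7,11-trien-1-yl. TES = triethylsilyl.

Step 1
Reactants: 1 (2E,6E)-farnesol
Product: 2 (2E,6E)-farnesal
Conditions: MnO2, CH2Cl2, 20 °C
Reagents that add atoms: none
Why: Allylic alcohol oxidation with MnO2 stops at the aldehyde and leaves the E geometry of the conjugated alkene untouched.

Step 2
Reactants: 2 (2E,6E)-farnesal
Product: 3 (3E,7E)-4,8,12-trimethyltrideca-1,3,7,11-tetraene
Conditions: Ph3PCH3Br, n-BuLi, THF, 0 to 20 °C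
Reagents that add atoms: methyltriphenylphosphonium bromide, C[P+](c1ccccc1)(c1ccccc1)c1ccccc1.[Br-]
Why: Wittig methylenation of the enal with Ph3P=CH2 gives the terminal diene without touching the trisubstituted alkenes.

Step 3
Reactants: 3 (3E,7E)-4,8,12-trimethyltrideca-1,3,7,11-tetraene
Product: 5 (3E,7E)-homofarnesol, via alkylborane 4 (not isolated)
Conditions: 9-BBN, THF, 0 to 20 °C; then NaOH, H2O2, 0 °C
Reagents that add atoms: hydrogen peroxide, OO
Why: Hydroboration–oxidation, in which the bulky borane adds only to the monosubstituted end of the diene with boron on the terminal carbon, so oxidation gives the primary homoallylic alcohol.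

Step 4
Reactants: 5 (3E,7E)-homofarnesol
Product: 6 (3E,7E)-homofarnesyl iodide
Conditions: I2, PPh3, imidazole, CH2Cl2, 0 °C
Reagents that add atoms: iodine, II
Why: Appel-type iodination converts the primary alcohol into the iodide under buffered conditions that spare the acid-sensitive polyene.

Step 5
Reactants: 7 (R)-mevalonolactone; 6 (3E,7E)-homofarnesyl iodide
Product: 9 (4R)-4-hydroxy-4-methyl-3-hF-oxan-2-one as both C3 epimers, via dilithium dianion 8 (not isolated)
Conditions: LiN(iPr)2 (2.2 equiv), THF, −78 to −30 °C; then 6, DMPU, −78 to 0 °C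
Reagents that add atoms: none
Why: Fráter–Seebach-type dianion alkylation, in which the alkoxide blocks β-elimination while the enolate carbon displaces the primary iodide by SN2; C6 comes unchanged from the chiral pool and the configuration of the new tertiary C1 is irrelevant because it is enolised again in step 7.

Step 6
Reactants: 9 (4R)-4-hydroxy-4-methyl-3-hF-oxan-2-one
Product: 10 (bromomethyl)dimethylsilyl ether of 9
Conditions: BrCH2SiMe2Cl, imidazole, DMF, 0 to 20 °C
Reagents that add atoms: (bromomethyl)chlorodimethylsilane, C[Si](C)(Cl)CBr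
Why: Silylation of the tertiary alcohol with a small chlorodimethylsilane places the one-carbon electrophile on the C6 oxygen as a temporary silicon tether.

Step 7
Reactants: 10 (bromomethyl)dimethylsilyl ether of 9
Product: 13 (3R,4R)-4-hydroxy-3-(hydroxymethyl)-4-methyl-3-hF-oxan-2-one, via lithium enolate 11 (not isolated), via bicyclic oxasilolane 12 (not isolated)
Conditions: LiN(iPr)2, THF, −78 to 0 °C; then KF, KHCO3, H2O2, THF/MeOH, 20 °C
Reagents that add atoms: hydrogen peroxide, OO
Why: Intramolecular enolate C-alkylation by the α-bromo silane (5-exo-tet) followed by Tamao oxidation of the C–Si bond; the two-atom O–Si tether can reach the planar C1 enolate only on the ring face that carries the C6 oxygen, so the new CH2 (later CH2OH) is set cis to the C6 oxygen and C1 becomes quaternary with the required configuration.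

Step 8
Reactants: 13 (3R,4R)-4-hydroxy-3-(hydroxymethyl)-4-methyl-3-hF-oxan-2-one
Product: 14 bis-TES ether of 13
Conditions: Et3SiOTf, 2,6-lutidine, CH2Cl2, −78 to 0 °C
Reagents that add atoms: triethylsilyl trifluoromethanesulfonate, CC[Si](CC)(CC)OS(=O)(=O)C(F)(F)F
Why: Silyl triflate with a hindered pyridine base silylates both the primary and the hindered tertiary hydroxyl while buffering the acid that could cyclise the polyene.

Step 9
Reactants: 14 bis-TES ether of 13
Product: 15 lactol of 14 (both anomers)
Conditions: iBu2AlH, CH2Cl2, −78 °C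
Reagents that add atoms: none
Why: Half-reduction of the lactone, whose aluminium hemiacetal is stable at low temperature and gives the lactol on work-up.

Step 10
Reactants: 15 lactol of 14
Product: 16 acyclic alcohol with C1 vinyl and C4 primary OH
Conditions: Ph3PCH3Br, n-BuLi, THF, −20 to 20 °C
Reagents that add atoms: methyltriphenylphosphonium bromide, C[P+](c1ccccc1)(c1ccccc1)c1ccccc1.[Br-]
Why: Wittig methylenation of the hydroxy aldehyde in equilibrium with the lactol turns the former lactone carbon into the C1 vinyl group and frees the C4 alcohol, a lithium base and low temperature being chosen to suppress silyl migration to the new alkoxide.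

Step 11
Reactants: 16 acyclic alcohol with C1 vinyl and C4 primary OH
Product: 17 primary iodide at C4
Conditions: I2, PPh3, imidazole, CH2Cl2, 0 °C
Reagents that add atoms: iodine, II
Why: Appel-type iodination of the only free, unhindered primary alcohol proceeds under buffered conditions that leave both silyl ethers and all alkenes intact.

Step 12
Reactants: 17 primary iodide at C4; 18 1-propynyllithium
Product: 19 bis-TES 1,7-enyne
Conditions: THF/DMPU, −78 to 20 °C
Reagents that add atoms: none
Why: SN2 alkylation of the alkynyllithium by the unbranched primary iodide in a dipolar cosolvent attaches C3, C7 and the C7 methyl group.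

Step 13
Reactants: 19 bis-TES 1,7-enyne
Product: 20 enyne with free C1–CH2OH and C6–OTES (C1 R; C6 R)
Conditions: PPTS (cat.), MeOH/CH2Cl2, 0 °C
Reagents that add atoms: none
Why: Acid-catalysed methanolysis cleaves the primary silyl ether much faster than the tertiary one on the fully substituted C6, so only the C1 hydroxymethyl group is freed.

Step 14
Reactants: 20 enyne with free C1–CH2OH and C6–OTES
Product: 24 cyclohexane diiodide (CH2I on C2; Z vinyl iodide at C7; C1 R; C2 R; C6 R), via titanium alkoxide 21 (not isolated), via alkyne complex 22 (not isolated), via titanacyclopentene 23 (not isolated)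
Conditions: n-BuLi, toluene, −78 °C; ClTi(OiPr)3, then c-C5H9MgCl, −78 to −30 °C; then I2, THF, −78 to 0 °C; cold aq. NH4Cl/Na2S2O3
Reagents that add atoms: iodine, II
Why: The lithium alkoxide of 20 is transferred to ClTi(OiPr)3 to give 21, two equivalents of c-C5H9MgCl reduce that centre to divalent titanium with loss of cyclopentane and cyclopentene, the C3≡C7 alkyne binds to give 22, and the C1 vinyl group inserts into the Ti–C3 bond to give 23, whose two C–Ti bonds are cleaved by I2 with retention. The closest known reaction type is the Ti(OiPr)4/Grignard-mediated bicyclisation of 1,6- and 1,7-enynes followed by iodinolysis, here combined with alkoxide-directed titanium alkyne–alkene coupling. The cyclohexane closes by C2–C3 bond formation in an exo mode at both π systems (6-exo-trig at the vinyl group, 6-exo-dig at the alkyne), which leaves carbon a and C7 outside the ring. The new stereocentre C2 is controlled by the titanium-bound C1 CH2O oxygen, because only insertion on the vinyl face that places carbon a cis to CH2O allows the six-membered O–Ti–Ca–C2–C1–CH2 chelate, and the syn addition of C2 and titanium across the alkyne puts titanium, and then iodine, on C7 cis to C2. The step needs facial selectivity at the vinyl group and chemoselectivity over the three trisubstituted chain alkenes; the first is secured by the covalent alkoxide tether, the second by the fact that trisubstituted alkenes do not compete with the alkyne for divalent titanium. The quench is kept cold and mildly acidic because the freed alkoxide sits cis to the new CH2I group and could otherwise close a tetrahydrofuran.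

Step 15
Reactants: 24 cyclohexane diiodide
Product: 25 C1–CH2OTES ether of 24
Conditions: Et3SiCl, imidazole, DMF, 0 °C
Reagents that add atoms: chlorotriethylsilane, CC[Si](Cl)(CC)CC
Why: Silylation of the neopentyl alcohol under weakly basic conditions prevents its alkoxide from displacing the cis iodomethyl group in the next, strongly basic step.

Step 16
Reactants: 25 C1–CH2OTES ether of 24; 26 tert-butyl acetate
Product: 28 tert-butyl ester with the arm CH2CH2CO2tBu on C2, via lithium enolate 27 (not isolated)
Conditions: LiN(iPr)2, THF, −78 °C; then 25, DMPU, −78 to −20 °C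
Reagents that add atoms: none
Why: SN2 alkylation of the lithium ester enolate by the primary iodide adds arm carbons b and c, the vinyl iodide being inert to enolates and the dipolar cosolvent favouring substitution over elimination.

Step 17
Reactants: 28 tert-butyl ester with vinyl iodide
Product: 29 methyl (Z)-enoate at C7
Conditions: PdCl2(PPh3)2 (cat.), CO (1 atm), MeOH, Et3N, DMF, 60 °C
Reagents that add atoms: carbon monoxide, [C-]#[O+]; methanol, CO
Why: Palladium-catalysed alkoxycarbonylation, in which oxidative addition of zerovalent palladium to the vinyl iodide, CO insertion and methanolysis all retain the alkene geometry, so the ester carbon ends up cis to C2.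

Step 18
Reactants: 29 methyl (Z)-enoate at C7
Product: 30 diol (C7–CH2OH and arm CH2CH2CH2OH)
Conditions: iBu2AlH (excess), CH2Cl2, −78 to 0 °C
Reagents that add atoms: none
Why: Hydride reduction by iBu2AlH converts the enoate by 1,2-addition into the allylic alcohol and the tert-butyl ester into the primary alcohol while silyl ethers and alkenes are untouched.

Step 19
Reactants: 30 diol
Product: 31 bis-TES ether of the target
Conditions: MnO2, CH2Cl2, 20 °C
Reagents that add atoms: none
Why: Chemoselective allylic oxidation with MnO2 gives the enal without isomerising the tetrasubstituted alkene and leaves the saturated primary alcohol alone.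

Step 20
Reactants: 31 bis-TES ether of the target
Product: 32 target CNP0284886.2
Conditions: HF·pyridine, pyridine, THF, 0 to 20 °C
Reagents that add atoms: none
Why: Fluoride-mediated desilylation under buffered, weakly acidic conditions removes both triethylsilyl groups without deconjugating or isomerising the Z enal.

Compound list
1 | (2E,6E)-farnesol | CC(C)=CCC/C(C)=C/CC/C(C)=C/CO | starting material
2 | (2E,6E)-farnesal | CC(C)=CCC/C(C)=C/CC/C(C)=C/C=O | intermediate
3 | (3E,7E)-4,8,12-trimethyltrideca-1,3,7,11-tetraene | CC(C)=CCC/C(C)=C/CC/C(C)=C/C=C | intermediate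
4 | B-homofarnesyl-9-borabicyclo[3.3.1]nonane | CC(C)=CCC/C(C)=C/CC/C(C)=C/CCB1C2CCCC1CCC2 | intermediate (not isolated)
5 | (3E,7E)-homofarnesol | CC(C)=CCC/C(C)=C/CC/C(C)=C/CCO | intermediate
6 | (3E,7E)-homofarnesyl iodide | CC(C)=CCC/C(C)=C/CC/C(C)=C/CCI | intermediate
7 | (R)-mevalonolactone, (4R)-4-hydroxy-4-methyloxan-2-one | O=C1C[C@](C)(O)CCO1 | starting material
8 | dilithium dianion of 7 (lithium enolate, lithium alkoxide at C6) | [Li]OC1=C[C@](C)(O[Li])CCO1 | intermediate (not isolated)
9 | (4R)-4-hydroxy-4-methyl-3-hF-oxan-2-one, both C3 epimers | CC(C)=CCC/C(C)=C/CC/C(C)=C/CCC(C1=O)[C@](C)(O)CCO1 | intermediate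
10 | (bromomethyl)dimethylsilyl ether of 9 at the C6 oxygen | CC(C)=CCC/C(C)=C/CC/C(C)=C/CCC(C1=O)[C@](C)(O[Si](C)(C)CBr)CCO1 | intermediate
11 | lithium enolate of 10 | CC(C)=CCC/C(C)=C/CC/C(C)=C/CCC(=C1O[Li])[C@](C)(O[Si](C)(C)CBr)CCO1 | intermediate (not isolated)
12 | cis-fused oxasilolane lactone (ring C1–CH2–SiMe2–O–C6 on the six-membered lactone, CH2 cis to the C6 oxygen) | CC(C)=CCC/C(C)=C/CC/C(C)=C/CC[C@](C[Si](C)(C)O2)(C1=O)[C@@]2(C)CCO1 | intermediate (not isolated)
13 | (3R,4R)-4-hydroxy-3-(hydroxymethyl)-4-methyl-3-hF-oxan-2-one (CH2OH cis to OH) | CC(C)=CCC/C(C)=C/CC/C(C)=C/CC[C@](CO)(C1=O)[C@](C)(O)CCO1 | intermediate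
14 | bis-TES ether of 13 | CC(C)=CCC/C(C)=C/CC/C(C)=C/CC[C@](CO[Si](CC)(CC)CC)(C1=O)[C@](C)(O[Si](CC)(CC)CC)CCO1 | intermediate
15 | lactol of 14, both anomers, C1 and C6 unchanged | CC(C)=CCC/C(C)=C/CC/C(C)=C/CC[C@](CO[Si](CC)(CC)CC)(C1O)[C@](C)(O[Si](CC)(CC)CC)CCO1 | intermediate
16 | acyclic alcohol: C1 (R) with CH2OTES, vinyl and hF; C6 (R) with CH3 and OTES; C5H2–C4H2OH | CC(C)=CCC/C(C)=C/CC/C(C)=C/CC[C@](CO[Si](CC)(CC)CC)(C=C)[C@](C)(O[Si](CC)(CC)CC)CCO | intermediate
17 | primary iodide of 16 (C4–I) | CC(C)=CCC/C(C)=C/CC/C(C)=C/CC[C@](CO[Si](CC)(CC)CC)(C=C)[C@](C)(O[Si](CC)(CC)CC)CCI | intermediate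
18 | 1-propynyllithium | [Li]C#CC | starting material
19 | bis-TES 1,7-enyne (C4 bonded to C3≡C7–CH3) | CC(C)=CCC/C(C)=C/CC/C(C)=C/CC[C@](CO[Si](CC)(CC)CC)(C=C)[C@](C)(O[Si](CC)(CC)CC)CCC#CC | intermediate
20 | key-step precursor: 1,7-enyne with free C1–CH2OH and C6–OTES (C1 R, C6 R) | CC(C)=CCC/C(C)=C/CC/C(C)=C/CC[C@](CO)(C=C)[C@](C)(O[Si](CC)(CC)CC)CCC#CC | intermediate
21 | triisopropoxytitanium alkoxide of 20 | CC(C)=CCC/C(C)=C/CC/C(C)=C/CC[C@](CO[Ti](OC(C)C)(OC(C)C)OC(C)C)(C=C)[C@](C)(O[Si](CC)(CC)CC)CCC#CC | intermediate (not isolated)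
22 | alkoxide-bound alkyne complex of divalent titanium (titanacyclopropene at C3/C7, one OiPr) | CC(C)=CCC/C(C)=C/CC/C(C)=C/CC[C@](CO2)(C=C)[C@](C)(O[Si](CC)(CC)CC)CCC3=C(C)[Ti]23OC(C)C | intermediate (not isolated)
23 | alkoxide-chelated titanacyclopentene (Ti bonded to C7, carbon a, the C1 CH2O oxygen and one OiPr) | CC(C)=CCC/C(C)=C/CC/C(C)=C/CC[C@]1(CO2)[C@@H](C3)/C(=C(/C)[Ti]23OC(C)C)CC[C@@]1(C)O[Si](CC)(CC)CC | intermediate (not isolated)
24 | key-step product: cyclohexane with CH2I on C2, (Z)-C3=C7(CH3)I, free C1–CH2OH, C6–OTES (C1 R, C2 R, C6 R) | CC(C)=CCC/C(C)=C/CC/C(C)=C/CC[C@]1(CO)[C@@H](CI)/C(=C(/C)I)CC[C@@]1(C)O[Si](CC)(CC)CC | intermediate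
25 | C1–CH2OTES ether of 24 | CC(C)=CCC/C(C)=C/CC/C(C)=C/CC[C@]1(CO[Si](CC)(CC)CC)[C@@H](CI)/C(=C(/C)I)CC[C@@]1(C)O[Si](CC)(CC)CC | intermediate
26 | tert-butyl acetate | CC(=O)OC(C)(C)C | starting material
27 | lithium enolate of tert-butyl acetate | [Li]OC(=C)OC(C)(C)C | intermediate (not isolated)
28 | tert-butyl ester: arm CH2CH2CO2tBu on C2, vinyl iodide retained | CC(C)=CCC/C(C)=C/CC/C(C)=C/CC[C@]1(CO[Si](CC)(CC)CC)[C@@H](CCC(=O)OC(C)(C)C)/C(=C(/C)I)CC[C@@]1(C)O[Si](CC)(CC)CC | intermediate
29 | methyl (Z)-enoate at C7, tert-butyl ester on the arm | CC(C)=CCC/C(C)=C/CC/C(C)=C/CC[C@]1(CO[Si](CC)(CC)CC)[C@@H](CCC(=O)OC(C)(C)C)/C(=C(/C)C(=O)OC)CC[C@@]1(C)O[Si](CC)(CC)CC | intermediate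
30 | diol: C7–CH2OH and arm CH2CH2CH2OH, both TES ethers retained | CC(C)=CCC/C(C)=C/CC/C(C)=C/CC[C@]1(CO[Si](CC)(CC)CC)[C@@H](CCCO)/C(=C(/C)CO)CC[C@@]1(C)O[Si](CC)(CC)CC | intermediate
31 | bis-TES ether of the target (Z enal) | CC(C)=CCC/C(C)=C/CC/C(C)=C/CC[C@]1(CO[Si](CC)(CC)CC)[C@@H](CCCO)/C(=C(/C)C=O)CC[C@@]1(C)O[Si](CC)(CC)CC | intermediate
32 | CNP0284886.2 (C1 R, C2 S, C6 R; Z enal) | CC(C)=CCC/C(C)=C/CC/C(C)=C/CC[C@]1(CO)[C@@H](CCCO)/C(=C(/C)C=O)CC[C@@]1(C)O | target

Total step count: 20. Longest linear sequence: 20 steps (1 to 32; compounds 7, 18 and 26 are bought).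

Steps most likely to fail

Step 14. The alkoxide may not stay on the titanium centre that carries the alkyne (alkoxide exchange between titanium centres). Ring closure would then proceed without the tether and facial selectivity at the vinyl group would be lost. Alternatively the hindered vinyl group on quaternary C1 may fail to insert, so that the alkyne complex is simply iodinated or protonated. The fallback sets out from 19 and gives up the tether. Zirconocene-mediated bicyclisation (Cp2ZrCl2, two equivalents of n-BuLi, THF, −78 to 20 °C; divalent zirconium) of the fully silylated enyne should give the zirconacyclopentene F1. Iodinolysis of both C–Zr bonds then gives 25 directly, together with its C2 epimer F2, because C2 is no longer directed. The epimers are separated by chromatography and the route is rejoined at 25.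

Step 7. β-Elimination of the silyloxy group from the lactone enolate, or attack of the amide base at silicon, may outrun the ring closure. The fallback sets out from 9 and replaces the tethered alkylation by an intermolecular aldol reaction. Two equivalents of LiN(iPr)2 give the dilithium dianion F3, which is treated at −78 °C with gaseous monomeric formaldehyde. Face selectivity is then decided by competition between the C6 methyl group and the lithium alkoxide, so 13 must be expected together with its C1 epimer F4. The two are separated and assigned by NOE on the derived acetonides, and the route is rejoined at 13.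

Step 16. Substitution at the β-branched iodide next to quaternary C1 may be slow enough for E2 elimination toward the conjugated exocyclic diene to take over with the strongly basic ester enolate. The fallback sets out from 25 and uses a soft, weakly basic nucleophile. Dimethyl malonate with NaH in DMF at 60 °C should give the malonate F5. Krapcho dealkoxycarbonylation (NaCl, wet DMSO, 150 °C) gives the methyl ester F6. Carbonylation as in step 17 gives the dimethyl diester F7, and iBu2AlH as in step 18 reduces both esters, so the route is rejoined at 30.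

Further compounds
F1 | step 14 | zirconacyclopentene from 19 (Cp2Zr bonded to C7 and carbon a, both oxygens as TES ethers) | CC(C)=CCC/C(C)=C/CC/C(C)=C/CC[C@]1(CO[Si](CC)(CC)CC)[C@@H](C2)/C(=C(/C)[Zr]2(C3C=CC=C3)C3C=CC=C3)CC[C@@]1(C)O[Si](CC)(CC)CC
F2 | step 14 | C2 epimer of 25 | CC(C)=CCC/C(C)=C/CC/C(C)=C/CC[C@]1(CO[Si](CC)(CC)CC)[C@H](CI)/C(=C(/C)I)CC[C@@]1(C)O[Si](CC)(CC)CC
F3 | step 7 | dilithium dianion of 9 | CC(C)=CCC/C(C)=C/CC/C(C)=C/CCC(=C1O[Li])[C@](C)(O[Li])CCO1
F4 | step 7 | C1 epimer of 13 (CH2OH trans to OH) | CC(C)=CCC/C(C)=C/CC/C(C)=C/CC[C@@](CO)(C1=O)[C@](C)(O)CCO1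
F5 | step 16 | dimethyl malonate adduct of 25 (arm CH2CH(CO2Me)2) | CC(C)=CCC/C(C)=C/CC/C(C)=C/CC[C@]1(CO[Si](CC)(CC)CC)[C@@H](CC(C(=O)OC)C(=O)OC)/C(=C(/C)I)CC[C@@]1(C)O[Si](CC)(CC)CC
F6 | step 16 | methyl ester with arm CH2CH2CO2Me, vinyl iodide retained | CC(C)=CCC/C(C)=C/CC/C(C)=C/CC[C@]1(CO[Si](CC)(CC)CC)[C@@H](CCC(=O)OC)/C(=C(/C)I)CC[C@@]1(C)O[Si](CC)(CC)CC
F7 | step 16 | dimethyl diester (arm CO2Me and Z C7–CO2Me) | CC(C)=CCC/C(C)=C/CC/C(C)=C/CC[C@]1(CO[Si](CC)(CC)CC)[C@@H](CCC(=O)OC)/C(=C(/C)C(=O)OC)CC[C@@]1(C)O[Si](CC)(CC)CC
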